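**Retrosynthetic overview**

1. Only the oxolane ring has to be made; both arenes are bought. As in lignan biosynthesis, it is cut in one operation at C8–C8' and at C7–O(C9').
2. This leaves the two phenylpropene halves: a cinnamyl alcohol (from cinnamic acid 1 through mixed anhydride 2, giving alcohol 3) and propenylbenzene 4.
3. Forward: one-electron oxidation of the alkene pair forms C8–C8'; the C9' hydroxyl closes the ring onto the quinone-methide-like C7 cation; the remaining C7' radical takes up O2 (in place of biosynthetic water) to give hydroperoxide 5, reduced in the same flask to target 6.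
4. All four stereocentres arise in that step: C8/C8' under a chiral counter-anion (standing in for a dirigent protein), C7 and C7' by substrate control.
5. Ring order: no ring before step 2; oxolane closure follows the C–C coupling and precedes oxygenation at C7'.

Numbering and assumption: lignan numbering is used for atoms (C7/C8/C9 = ArCH, CH, CH3 from 4, i.e. oxolane C5, C4 and the 4-methyl; C7'/C8'/C9' = carbinol carbon, oxolane C3 and oxolane C2 from 3); which enantiomer of the chiral anion gives the (7S,8S,8'R) series is fixed in a pilot run and is written as (S,S) below.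

**Route**

Step 1
Reactants: 1 (E)-3-(3,4-dimethoxyphenyl)prop-2-enoic acid
Product: 3 (E)-3-(3,4-dimethoxyphenyl)prop-2-en-1-ol, via mixed ethyl carbonic anhydride 2 (not isolated)
Conditions: ClCO2Et, Et3N, THF, −10 °C; filter; then NaBH4, THF–H2O, 0 to 20 °C
Reagents that add atoms: none
Why: Mixed-anhydride activation followed by borohydride reduction is a standard 1,2-selective way from cinnamic acids to cinnamyl alcohols that leaves the E alkene untouched and forms no stereocentre.

Step 2
Reactants: 3 (E)-3-(3,4-dimethoxyphenyl)prop-2-en-1-ol; 4 1,2-dimethoxy-4-[(E)-prop-1-enyl]benzene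
Product: 6 (R)-(3,4-dimethoxyphenyl)[(3R,4S,5S)-5-(3,4-dimethoxyphenyl)-4-methyloxolan-3-yl]methanol, via benzylic hydroperoxide 5 (not isolated)
Conditions: 4 (3 equiv), 9-mesitylthioxanthylium (S,S)-IDPi ion-pair photocatalyst (3 mol%), dry air (1 atm), CH2Cl2, −40 °C, green LEDs (525 nm), 3 added over 6 h; then PPh3 (1.5 equiv), −40 to 20 °C
Reagents that add atoms: dioxygen, O=O
Why: Proposed new method: the photo-excited thioxanthylium oxidises the alkene pair to an arylalkene radical cation that stays paired with the confined chiral IDPi anion and joins the partner alkene β-carbon to β-carbon (C8–C8', anti topology, which sets C8 and C8' absolutely and puts the methyl and the C7' arm cis on the later ring), the C9' hydroxyl then closes 5-exo onto the quinone-methide-like C7 benzylic cation with the aryl trans to the methyl (C7), the remaining C7' benzylic radical takes up O2 anti to C8 from its allylic-strain-minimised conformer (7'R) and the peroxyl radical is reduced by the thioxanthyl radical to turn the catalyst over, after which PPh3 reduces the O–O bond with retention; the closest known reaction types are the ion-pair-controlled asymmetric radical-cation [2+2] cycloaddition of propenyl anisoles with styrenes, the polar-radical-crossover cycloaddition of alkenols and the aerobic radical-cation [2+2+2] route to 1,2-dioxanes.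

**Compound list**

1 | (E)-3-(3,4-dimethoxyphenyl)prop-2-enoic acid | COc1ccc(/C=C/C(=O)O)cc1OC | starting material
2 | ethyl carbonic (E)-3-(3,4-dimethoxyphenyl)prop-2-enoic anhydride | CCOC(=O)OC(=O)/C=C/c1ccc(OC)c(OC)c1 | intermediate
3 | (E)-3-(3,4-dimethoxyphenyl)prop-2-en-1-ol | COc1ccc(/C=C/CO)cc1OC | intermediate
4 | 1,2-dimethoxy-4-[(E)-prop-1-enyl]benzene ((E)-methylisoeugenol) | COc1ccc(/C=C/C)cc1OC | starting material
5 | (2S,3S,4R)-2-(3,4-dimethoxyphenyl)-4-[(R)-(3,4-dimethoxyphenyl)(hydroperoxy)methyl]-3-methyloxolane | COc1ccc([C@H]2OC[C@H]([C@@H](OO)c3ccc(OC)c(OC)c3)[C@@H]2C)cc1OC | intermediate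
6 | (R)-(3,4-dimethoxyphenyl)[(3R,4S,5S)-5-(3,4-dimethoxyphenyl)-4-methyloxolan-3-yl]methanol | COc1ccc([C@H]2OC[C@H]([C@@H](O)c3ccc(OC)c(OC)c3)[C@@H]2C)cc1OC | target

**Totals and risks**

Total step count: 2. Longest linear sequence: 2 (1 to 3 to 6; 4 enters in step 2).

The route has only two steps, so step 2 is entered twice, once for each of its two independent stereochemical risks.

1. Step 2, absolute control of the C8–C8' coupling. The free hydroxyl, O2 and the hydroperoxide may loosen the ion pair, and the acid form of the anion may trigger Hock cleavage of 5. Homocoupling is held down by excess 4 and slow addition of 3; homodimer radical cations of 4 have no internal nucleophile and revert. If 6 is still formed with low enantiomeric purity, the fallback is classical resolution in place of asymmetric catalysis. It sets out from 3 and 4, which are coupled under the same aerobic conditions with achiral 2,4,6-triphenylpyrylium tetrafluoroborate (blue LEDs, CH2Cl2). This gives 5 together with the enantiomer of hydroperoxide 5 F1, and after PPh3 racemic 6, that is 6 together with the enantiomer of 6 F2. Esterification of the racemate with (S)-2-(6-methoxynaphthalen-2-yl)propanoic acid (EDC·HCl, DMAP, CH2Cl2) gives two diastereomers, the (S)-naproxen ester of 6 F3 and the (S)-naproxen ester of the enantiomer of 6 F4, separated on silica or by crystallisation. LiOH in THF–H2O cleaves F3 at the acyl–oxygen bond and the sequence comes back to the route at 6.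

2. Step 2, oxygen capture at C7'. If the C7' radical takes up O2 with poor face selectivity, 5 carries much of its 7'S epimer. The fallback is SN2 inversion in place of radical capture and sets out from 5 as formed. After the PPh3 reduction, the 7'-epimer of 6, (S)-(3,4-dimethoxyphenyl)[(3R,4S,5S)-5-(3,4-dimethoxyphenyl)-4-methyloxolan-3-yl]methanol F5, is separated from 6 by chromatography. A Mitsunobu reaction (4-nitrobenzoic acid, PPh3, DIAD, toluene, 0 °C) converts it into the inverted ester, the 4-nitrobenzoate of 6 F6. If ionisation of the electron-rich benzylic centre competes, the cation is captured from the same anti-to-C8 face and leads to the same ester; elimination to the styrene is the side reaction to watch. K2CO3 in MeOH removes the ester and the sequence comes back at 6.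

3. Step 1. The risks are partial conjugate reduction and incomplete activation of the acid. The fallback uses an isolated ester and an aluminium hydride in place of borohydride on an activated acid, and sets out from 1. Fischer esterification (MeOH, cat. H2SO4, reflux) gives methyl (E)-3-(3,4-dimethoxyphenyl)prop-2-enoate F7. Reduction with i-Bu2AlH (2.2 equiv, CH2Cl2, −78 °C) occurs only at the carbonyl and comes back at 3.

**Further compounds**

F1 | step 2 | (2R,3R,4S)-2-(3,4-dimethoxyphenyl)-4-[(S)-(3,4-dimethoxyphenyl)(hydroperoxy)methyl]-3-methyloxolane (enantiomer of 5) | COc1ccc([C@@H]2OC[C@@H]([C@H](OO)c3ccc(OC)c(OC)c3)[C@H]2C)cc1OC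
F2 | step 2 | (S)-(3,4-dimethoxyphenyl)[(3S,4R,5R)-5-(3,4-dimethoxyphenyl)-4-methyloxolan-3-yl]methanol (enantiomer of 6) | COc1ccc([C@@H]2OC[C@@H]([C@H](O)c3ccc(OC)c(OC)c3)[C@H]2C)cc1OC
F3 | step 2 | (R)-(3,4-dimethoxyphenyl)[(3R,4S,5S)-5-(3,4-dimethoxyphenyl)-4-methyloxolan-3-yl]methyl (S)-2-(6-methoxynaphthalen-2-yl)propanoate | COc1ccc([C@H]2OC[C@H]([C@@H](OC(=O)[C@@H](C)c3ccc4cc(OC)ccc4c3)c3ccc(OC)c(OC)c3)[C@@H]2C)cc1OC
F4 | step 2 | (S)-(3,4-dimethoxyphenyl)[(3S,4R,5R)-5-(3,4-dimethoxyphenyl)-4-methyloxolan-3-yl]methyl (S)-2-(6-methoxynaphthalen-2-yl)propanoate | COc1ccc([C@@H]2OC[C@@H]([C@H](OC(=O)[C@@H](C)c3ccc4cc(OC)ccc4c3)c3ccc(OC)c(OC)c3)[C@H]2C)cc1OC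
F5 | step 2 | (S)-(3,4-dimethoxyphenyl)[(3R,4S,5S)-5-(3,4-dimethoxyphenyl)-4-methyloxolan-3-yl]methanol (7'-epimer of 6) | COc1ccc([C@H]2OC[C@H]([C@H](O)c3ccc(OC)c(OC)c3)[C@@H]2C)cc1OC
F6 | step 2 | (R)-(3,4-dimethoxyphenyl)[(3R,4S,5S)-5-(3,4-dimethoxyphenyl)-4-methyloxolan-3-yl]methyl 4-nitrobenzoate | COc1ccc([C@H]2OC[C@H]([C@@H](OC(=O)c3ccc(cc3)[N+](=O)[O-])c3ccc(OC)c(OC)c3)[C@@H]2C)cc1OC
F7 | step 1 | methyl (E)-3-(3,4-dimethoxyphenyl)prop-2-enoate | COC(=O)/C=C/c1ccc(OC)c(OC)c1
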